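# Proposed total synthesis of the target, (2R,4R)

## Structural features

The target is a flavan–chalcone hybrid. A 2-phenylchroman (ring C: O1, C2, C3, C4; ring A: C4a–C8a with 5-OMe, 7-OH, 8-OMe; ring B: the phenyl on C2) is bonded through C4 to C3' of a 2',6'-dihydroxy-4'-methoxychalcone (ring A': C1'–C6', cinnamoyl on C1'). The only stereocentres, C2 and C4, stand 1,3 to each other across the C3 methylene. The SMILES reads as (2R,4R), that is 2,4-trans, with ring B equatorial and ring A' axial, the arrangement that avoids the peri contact between ring A' and 5-OMe.

C4 is a diarylmethine between two di-ortho-oxygenated arenes (5-OMe and O1 on ring A, 2'-OH and 4'-OMe on ring A'). C4–C3' is therefore the most hindered bond and, like an interflavan bond, can be cleaved again by acid. The 2',6'-dihydroxychalcone ring-closes by oxa-Michael addition under acid or base, its enone excludes hydrogenolysis, hydride reagents and hard carbanions late in the route, and the electron-rich phenols are air-sensitive. Ring A has a 1,2,3,5-tetraoxygenation pattern with alternating methylated and free (or ring) oxygens that no cheap arene offers.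

The real difficulty is to make C4–C3' with absolute control and to place C2 trans to it. Whenever hydrogen is the last group to arrive at C2 or C4, it enters anti to the substituent on the other centre and the 2,4-cis flavan results.

The key step exploits two features. First, both aryl groups on C4 carry an oxygen ortho to C4 (O1 on C8a, the 2'-OH on C2') and both oxygens can reach C2. Without ring B, C2 is an aldehyde carbon that these oxygens clamp into a dibenzo-fused 2,8-dioxabicyclo[3.3.1]nonane. Second, C3' and C5' of the free ring A' ketone are equivalent, so the union has only one possible outcome.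

## Logic of the disconnections

**19 to 15 and 16.**
- Bond cut: C2–C(ipso) of ring B. In the same move the 2'-oxygen is bonded back to C2, so C2–O2' is the bond broken in the forward sense.
- Reason: C2 is the one place where a carbon group can arrive last. A group arriving last at C2 enters anti to the axial ring A' on C4. For carbon this gives the 2,4-trans relation; for hydrogen it gives cis. O2' stands ortho to the acyl group and leaves as a vinylogous carboxylate.
- Gain: C2 is no longer an independent stereochemical problem, six carbons leave, the 2'-OH is masked, and a rigid bicycle of two arenes and a C3 chain remains.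
- Demand: the forward step must break C2–O2' and not C2–O1, must spare enone and ketone, and must transfer phenyl from outside, not from a metal held by the departing oxygen.

**15 to 13 and 14.**
- Bond cut: Cα=Cβ of the enone.
- Reason: in 13 the bridge holds O2' as an ether. The ketone is then a 2-alkoxy-6-hydroxyaryl methyl ketone, the type on which base-mediated condensation is reliable, and an acetal is inert to hydroxide.
- Gain: seven carbons and the fragile enone are absent from every earlier step, including the only acidic one.
- Demand: base only, and a buffered neutralisation.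

**13 to 10 and 11 (key disconnection).**
- Bonds cut: C4–C3', C2–O2' and C2–O1, that is both pyran rings of the bicycle.
- Reason: 10 is achiral and flat, carries no ring B, and holds C2 at the aldehyde level. 11 is commercial, and its two free ring positions are equivalent.
- Gain: a bicycle with two stereocentres falls apart into two achiral monocyclic arenes. C4 needs one catalyst-controlled event, and C2 follows from C4 through the bridge.
- Demand: face-selective C–C bond formation at a hindered β-carbon, then a convergent acid stage.
- In one sentence: an aminocatalytic Friedel–Crafts/double acetalisation cascade welds 10 and 11 into 13. This sentence does not fit the coupling of a finished flavan with a chalcone.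

**10 to 6 and 7.**
- Bond cut: C4–C4a.
- Reason: 6 has C2v symmetry, its two ring hydrogens are equivalent, and each is flanked by two directing oxygens, so metalation has one outcome. 7 delivers C2–C3–C4 at the right oxidation level in one operation.
- Gain: the whole C3 chain.
- Demand: 1,2-addition to 7, and a quench mild enough for the MOM groups.

**6 to 5, 2 and 1.**
- Bonds cut: the O–CH3 bond on the C8 oxygen, the C8–O bond, and the two O–CH2OCH3 bonds.
- Reason: in 2 the carbon between the two protected oxygens is the most acidic position, which is exactly where the fourth oxygen of ring A belongs.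
- Gain: the awkward tetraoxygenated ring A is traced to commercial 1.
- Demand: regioselective metalation, and prompt methylation of the oxidation-prone 5.

## Other disconnections considered

Alternative 1: Cut C4–C3' in the finished flavan, the first idea that comes to mind. Forward: the enantioenriched flavanone A1 is reduced to the flavan-4-ol A2, acid ionises A2 to the C4 cation, and the chalcone A3 attacks trans to ring B. The diastereoselectivity is sound, but the plan has three weaknesses.
- All absolute information must be bought with A1, a 5-alkoxyflavanone that can racemise by retro-oxa-Michael opening. It needs its own asymmetric synthesis on the same tetraoxygenated ring A.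
- The acid that ionises A2 also promotes oxa-Michael ring closure of A3 and can re-cleave the new C4–C3' bond. The coupling therefore runs under equilibrium, with a second alkylation at C5' as a drain.
- The key step adds one bond to a precursor almost as complex as the target.

The chosen plan sets C4 catalytically on achiral material and keeps the enone away from acid.

Alternative 2: Keep ring B and cut C4–C3' and C2–O2' at the flavylium level. Forward: the flat flavylium salt A4 is dearomatised by 11 under chiral-anion catalysis to the 2-phenyl bridged ketal A5, and C2–O2' is then cleaved reductively. Here hydrogen is the last group to reach C2.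
- External hydride donors (silanes, borohydrides) approach anti to the axial ring A' and to the departing O2', which leads to the 2,4-cis flavan A6.
- Hydride donors that deliver with retention because they bind the leaving oxygen (aluminium hydrides) would also reduce the aryl ketone.
- A trialkoxyflavylium ion is in addition a weak electrophile.

The chosen plan uses the same bicycle but exchanges the roles of H and phenyl on C2, so that the inherent anti attack gives trans.

Alternative 3: Cut C3–C4 and O1–C2. Forward: the benzhydrol A7 is dehydrated by a chiral Brønsted acid to the ortho-quinone methide A8, which undergoes a hetero-Diels–Alder reaction with styrene A9 and sets both centres at once. Grounds against it: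
- The methide carbon lies between two trioxygenated arenes and is so stabilised that the weakly nucleophilic A9 should react very slowly.
- The catalyst would have to tell apart two nearly identical 2-hydroxy-6-methoxyaryl groups to define C4.
- Either ortho-OH (on C8a or on C2') can close the ring, which gives constitutional isomers.
- The endo mode of an E-configured A8 leads to the cis series of A6.
- A7 is not shorter to make than 13.

Key step: step 5

Remark on the chemistry: flavan numbering (O1, C2, C3, C4, C4a–C8a; primed numbers for ring A') is kept for all intermediates. The target SMILES is read as (2R,4R), 2,4-trans. Compounds 1, 7, 11, 14, 16 and the catalyst are taken as commercial.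

## Steps

Step 1
Reactants: 1 5-methoxyresorcinol (5-methoxybenzene-1,3-diol)
Product: 2 1-methoxy-3,5-bis(methoxymethoxy)benzene
Conditions: NaH, MOMCl, DMF, 0 °C to rt
Reagents that add atoms: chloromethyl methyl ether (MOMCl), COCCl
Why: Williamson-type O-alkylation of both phenoxides; MOM is chosen because it is a strong ortho-directing group for steps 2 and 4 and leaves by itself in the acid stage of step 5.

Step 2
Reactants: 2 1-methoxy-3,5-bis(methoxymethoxy)benzene
Product: 5 4-methoxy-2,6-bis(methoxymethoxy)phenol, via aryllithium 3 (not isolated), via dimethyl boronate 4 (not isolated)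
Conditions: n-BuLi, THF, 0 °C; B(OMe)3, −78 °C to rt; 30% H2O2, aq NaOH, 0 °C
Reagents that add atoms: hydrogen peroxide, OO (the new phenolic oxygen); trimethyl borate, COB(OC)OC (boron and methoxy groups of 4 only); n-butyllithium, [Li]CCCC (lithium of 3 only)
Why: Directed ortho-metalation should take place at the position flanked by two OMOM groups (cooperative chelation) rather than at the two positions between OMOM and OMe. Borylation and peroxide oxidation (1,2-shift of aryl from B to O) turn the C–Li bond into the C–O bond that becomes the C8 oxygen.

Step 3
Reactants: 5 4-methoxy-2,6-bis(methoxymethoxy)phenol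
Product: 6 2,5-dimethoxy-1,3-bis(methoxymethoxy)benzene
Conditions: MeI, K2CO3, DMF, rt
Reagents that add atoms: iodomethane, CI
Why: Williamson methylation of the only free phenol; it removes the oxidation-prone hydroquinone monoether and gives a C2v-symmetric arene whose two ring hydrogens are equivalent.

Step 4
Reactants: 6 2,5-dimethoxy-1,3-bis(methoxymethoxy)benzene; 7 (E)-3-(dimethylamino)prop-2-enal
Product: 10 (E)-3-[3,6-dimethoxy-2,4-bis(methoxymethoxy)phenyl]prop-2-enal, via aryllithium 8 (not isolated), via lithium alkoxide 9 (not isolated)
Conditions: n-BuLi, TMEDA, THF, 0 °C; 7, −78 to 0 °C; 1 M aq HCl to pH 4, 0 °C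
Reagents that add atoms: water, O (the aldehyde oxygen is exchanged with water in the hydrolysis of the vinylogous iminium ion, the alkoxide oxygen of 9 leaves as water); n-butyllithium, [Li]CCCC (lithium of 8 and 9 only)
Why: Directed ortho-metalation at a C–H flanked by OMOM and OMe (both free positions are equivalent) followed by 1,2-addition to the vinylogous formamide 7, a vinylogous formylation of an aryllithium. On mild acid the amino allylic alkoxide loses water to the vinylogous iminium ion, whose hydrolysis gives the conjugated E-enal.

Step 5
Reactants: 10 (E)-3-[3,6-dimethoxy-2,4-bis(methoxymethoxy)phenyl]prop-2-enal; 11 1-(2,6-dihydroxy-4-methoxyphenyl)ethanone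
Product: 13 (6S,12R)-1-(3,9-dihydroxy-1,4,11-trimethoxy-6H,12H-6,12-methanodibenzo[d,g][1,3]dioxocin-8-yl)ethanone (bridged acetal; C6 = flavan C2 and C12 = flavan C4), via lactol 12 (not isolated)
Conditions: (S)-α,α-diphenylprolinol trimethylsilyl ether (20 mol %), PhCO2H (20 mol %), CH2Cl2–MeCN, rt; then HCl (1.25 M in MeOH), 0 °C to rt
Reagents that add atoms: none
Why: 10 and the (S)-catalyst form the E, s-trans iminium ion, in which the CPh2(OSiMe3) group covers the Re face of C4, so that 11, a vinylogous acid that reacts through its phenolate like a cyclic 1,3-diketone, bonds with C3' to the open Si face and rearomatises to the (4R)-diarylmethine. The closest known reaction types are the iminium-catalysed Friedel–Crafts alkylation/hemiacetalisation of naphthols and electron-rich phenols with enals and the domino reaction of 2-hydroxycinnamaldehydes with 1,3-dicarbonyl compounds to bridged acetals. The first ring closes by 6-exo-trig addition of the 2'-OH group to the released aldehyde (lactol 12), which takes the aldehyde out of the iminium equilibrium. Methanolic HCl then removes both MOM groups as dimethoxymethane and ionises the lactol, and the freed C8a–OH closes the second ring by 6-exo-trig attack on the C2 oxocarbenium ion. C4 is set by the catalyst, and C2 is set by C4, because O2' on C2 and C3' on C4 belong to the same arene and must lie on the same face of ring C, which leaves (2S) as the only possible configuration. Regioselectivity needs no control: C3' and C5' of 11 are equivalent, the 4'-OMe and 5-OMe groups cannot cyclise, the 7-OH and 6'-OH groups stand para to C4 and cannot reach C2, and O-alkylation of 11 is reversible. A second alkylation at C5' is held back by a small excess of 11 and by the lower nucleophilicity of the hindered product. The bridged acetal is the thermodynamic sink of all lactol, methyl acetal and 4H-chromene isomers, so the acid stage is convergent.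

Step 6
Reactants: 13 bridged acetal ketone; 14 benzaldehyde
Product: 15 (E)-1-[(6S,12R)-3,9-dihydroxy-1,4,11-trimethoxy-6H,12H-6,12-methanodibenzo[d,g][1,3]dioxocin-8-yl]-3-phenylprop-2-en-1-one (bridged acetal chalcone)
Conditions: KOH (50% aq), EtOH, 0 °C to rt; AcOH to pH 6, 0 °C
Reagents that add atoms: none
Why: Claisen–Schmidt condensation (aldol addition, E1cB loss of water) gives the E-enone under thermodynamic control; the bridge holds O2' as an ether, so that 13 is a 2-alkoxy-6-hydroxyaryl methyl ketone, the substrate class on which this condensation is routine, and the acetal and both stereocentres are inert to hydroxide. Neutralisation with acetic acid at 0 °C avoids oxa-Michael closure of the 6'-OH group.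

Step 7
Reactants: 15 bridged acetal chalcone; 16 diphenylzinc
Product: 19 target, via bis(trimethylsilyl) ether 17 (not isolated), via tris(trimethylsilyl) ether 18 (not isolated)
Conditions: BSA, CH2Cl2, rt, evaporate; 16, TMSOTf, CH2Cl2–toluene, −78 to −30 °C; aq citric acid, MeOH, 0 °C
Reagents that add atoms: N,O-bis(trimethylsilyl)acetamide (BSA), CC(=N[Si](C)(C)C)O[Si](C)(C)C, and trimethylsilyl triflate, C[Si](C)(C)OS(=O)(=O)C(F)(F)F (silyl groups of 17 and 18 only; no atom of either stays in 19)
Why: Lewis-acid-promoted substitution of an acetal by an arylzinc reagent through an oxocarbenium ion, the reaction type of C-aryl glycoside synthesis; the silyl cation is taken up at the cinnamoyl/O2' site, where O2' leaves as a vinylogous carboxylate, whereas O1 on the electron-rich ring A is the better donor, so that C2–O2' and not C2–O1 should break. The silylated ring A' stays axial on C4 (bridge geometry, peri strain with 5-OMe) and covers the face of C2 that O2' has just left, so phenyl is transferred to the opposite face with inversion, (2S)-acetal to (2R)-flavan, that is 2,4-trans, and the other half-chair with an equatorial ring A' gives the same trans isomer by axial attack. Diphenylzinc without a copper or nickel catalyst should not add to the enone or the hindered ketone, and the citric acid work-up removes the three aryl silyl ethers without closing the chalcone.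

## Compound list

1 | 5-methoxyresorcinol | COc1cc(O)cc(O)c1 | starting material
2 | 1-methoxy-3,5-bis(methoxymethoxy)benzene | COCOc1cc(OC)cc(OCOC)c1 | intermediate
3 | [4-methoxy-2,6-bis(methoxymethoxy)phenyl]lithium | [Li]c1c(OCOC)cc(OC)cc1OCOC | intermediate
4 | dimethyl [4-methoxy-2,6-bis(methoxymethoxy)phenyl]boronate | COB(OC)c1c(OCOC)cc(OC)cc1OCOC | intermediate
5 | 4-methoxy-2,6-bis(methoxymethoxy)phenol | Oc1c(OCOC)cc(OC)cc1OCOC | intermediate
6 | 2,5-dimethoxy-1,3-bis(methoxymethoxy)benzene | COc1c(OCOC)cc(OC)cc1OCOC | intermediate
7 | (E)-3-(dimethylamino)prop-2-enal | CN(C)/C=C/C=O | starting material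
8 | [3,6-dimethoxy-2,4-bis(methoxymethoxy)phenyl]lithium | [Li]c1c(OC)cc(OCOC)c(OC)c1OCOC | intermediate
9 | lithium (E)-3-(dimethylamino)-1-[3,6-dimethoxy-2,4-bis(methoxymethoxy)phenyl]prop-2-en-1-olate (racemic) | CN(C)/C=C/C(O[Li])c1c(OC)cc(OCOC)c(OC)c1OCOC | intermediate
10 | (E)-3-[3,6-dimethoxy-2,4-bis(methoxymethoxy)phenyl]prop-2-enal | O=C/C=C/c1c(OC)cc(OCOC)c(OC)c1OCOC | intermediate
11 | 1-(2,6-dihydroxy-4-methoxyphenyl)ethanone | CC(=O)c1c(O)cc(OC)cc1O | starting material
12 | 1-{(4R)-4-[3,6-dimethoxy-2,4-bis(methoxymethoxy)phenyl]-2,7-dihydroxy-5-methoxychroman-8-yl}ethanone (lactol on ring A', both C2 epimers) | OC1C[C@@H](c2c(OC)cc(OCOC)c(OC)c2OCOC)c2c(OC)cc(O)c(C(C)=O)c2O1 | intermediate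
13 | (6S,12R)-1-(3,9-dihydroxy-1,4,11-trimethoxy-6H,12H-6,12-methanodibenzo[d,g][1,3]dioxocin-8-yl)ethanone (flavan numbering 2S,4R) | O1c2c(OC)c(O)cc(OC)c2[C@@H]2C[C@H]1Oc1c2c(OC)cc(O)c1C(C)=O | intermediate
14 | benzaldehyde | O=Cc1ccccc1 | starting material
15 | (E)-1-[(6S,12R)-3,9-dihydroxy-1,4,11-trimethoxy-6H,12H-6,12-methanodibenzo[d,g][1,3]dioxocin-8-yl]-3-phenylprop-2-en-1-one | O1c2c(OC)c(O)cc(OC)c2[C@@H]2C[C@H]1Oc1c2c(OC)cc(O)c1C(=O)/C=C/c1ccccc1 | intermediate
16 | diphenylzinc | c1ccccc1[Zn]c1ccccc1 | starting material
17 | 3,9-bis(trimethylsilyl) ether of 15 | O1c2c(OC)c(O[Si](C)(C)C)cc(OC)c2[C@@H]2C[C@H]1Oc1c2c(OC)cc(O[Si](C)(C)C)c1C(=O)/C=C/c1ccccc1 | intermediate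
18 | 7,2',6'-tris(trimethylsilyl) ether of 19 | COc1cc(O[Si](C)(C)C)c(C(=O)/C=C/c2ccccc2)c(O[Si](C)(C)C)c1[C@H]1C[C@H](c2ccccc2)Oc2c(OC)c(O[Si](C)(C)C)cc(OC)c21 | intermediate
19 | (E)-1-{2,6-dihydroxy-3-[(2R,4R)-7-hydroxy-5,8-dimethoxy-2-phenylchroman-4-yl]-4-methoxyphenyl}-3-phenylprop-2-en-1-one | COc1cc(O)c(C(=O)/C=C/c2ccccc2)c(O)c1[C@H]1C[C@H](c2ccccc2)Oc2c(OC)c(O)cc(OC)c21 | target

## Step count and least certain steps

Total step count: 7. Longest linear sequence: 7 steps (1, 2, 5, 6, 10, 13, 15, 19).

**Step 5 (key step).** The most likely failure is slow C–C bond formation. C4 of the iminium ion carries an electron-rich 2,6-dioxygenated aryl group, and the attacking C3' is itself flanked by OH and OMe. A racemic acid-catalysed background addition or parasitic binding of the catalyst could then take over and erode the enantiomeric purity. In the acid stage, transfer of methoxymethyl cations to the electron-rich rings and acidolysis of the C4–aryl bonds are the side processes to watch.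

The fallback exchanges the polarity of the two arenes, so that C4–C4a is formed instead of C4–C3'. It sets out from 6 and 11 and comes back at 13.
- Methanolic HCl frees 6 to 2,5-dimethoxybenzene-1,3-diol F1, a much stronger carbon nucleophile than 11, again with two equivalent positions.
- Rieche formylation of 11 (Cl2CHOMe, TiCl4) gives 3-acetyl-2,4-dihydroxy-6-methoxybenzaldehyde F2.
- Wittig homologation with (triphenylphosphoranylidene)acetaldehyde gives (E)-3-(3-acetyl-2,4-dihydroxy-6-methoxyphenyl)prop-2-enal F3. Its iminium ion is more electrophilic because ring A' carries the acyl group.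
- With the (R)-enantiomer of the catalyst (nucleophile and resident aryl group have changed places), F1 adds to F3 to give (3R)-3-(3-acetyl-2,4-dihydroxy-6-methoxyphenyl)-3-(2,4-dihydroxy-3,6-dimethoxyphenyl)propanal F4.
- A trace of acid closes F4 to the same 13.

**Step 7.** Four processes are most likely to go wrong:
- loss of the C3 proton from the oxocarbenium ion (return to the acetal on work-up, hence no conversion);
- phenyl transfer from a zinc centre held by the departing oxygen (erosion of facial selectivity);
- ionisation of the wrong C–O bond;
- attack on the silyl-activated enone.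

The fallback changes C2 from a cation to a radical and builds the enone afterwards. It sets out from 13 and comes back at 19.
- BSA gives the bis(trimethylsilyl) ether of 13 F5.
- TMSBr cleaves the same C2–O2' bond to the 2-bromochroman F6 (both C2 epimers).
- A nickel-catalysed Negishi coupling with PhZnBr (NiCl2·glyme, terpyridine ligand), the reaction type used for C-aryl glycosides from glycosyl bromides, takes both epimers through one planar C2 radical. This radical should be captured anti to the axial ring A' and give the tris(trimethylsilyl) ether of the trans-flavanyl ketone F7.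
- Citric acid in methanol gives 1-{2,6-dihydroxy-3-[(2R,4R)-7-hydroxy-5,8-dimethoxy-2-phenylchroman-4-yl]-4-methoxyphenyl}ethanone F8.
- Condensation of the lithium polyanion of F8 (excess LiHMDS, THF) with 14 gives 19.

**Step 6.** The likely problems are oxa-Michael closure of the 6'-OH group onto the new enone during neutralisation, and slow enolisation of the di-ortho-substituted ketone, which gives the Cannizzaro reaction of 14 time to compete. The fallback brings the cinnamoyl group in with the nucleophile. It sets out from 10, 11 and 14 and comes back at 15.
- 11 and 14 are condensed at the stage of the cheap building block to 2',6'-dihydroxy-4'-methoxychalcone F9.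
- F9 replaces 11 in the protocol of step 5 and passes through the cinnamoyl lactol F10.
- Methanolic HCl converts F10 into 15.

**Step 4.** The likely problems are incomplete metalation, premature loss of MOM groups in the acidic quench, and oligomerisation of the electron-rich enal. The fallback builds the chain as C1 plus C2 instead of C3. It sets out from 6 and comes back at 10.
- Metalation as before and quenching with DMF give 3,6-dimethoxy-2,4-bis(methoxymethoxy)benzaldehyde F11, which needs no acid.
- Wittig olefination of F11 with (triphenylphosphoranylidene)acetaldehyde in warm toluene gives 10.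

## Further compounds

F1 | step 5 | 2,5-dimethoxybenzene-1,3-diol | COc1cc(O)c(OC)c(O)c1
F2 | step 5 | 3-acetyl-2,4-dihydroxy-6-methoxybenzaldehyde | CC(=O)c1c(O)cc(OC)c(C=O)c1O
F3 | step 5 | (E)-3-(3-acetyl-2,4-dihydroxy-6-methoxyphenyl)prop-2-enal | CC(=O)c1c(O)cc(OC)c(/C=C/C=O)c1O
F4 | step 5 | (3R)-3-(3-acetyl-2,4-dihydroxy-6-methoxyphenyl)-3-(2,4-dihydroxy-3,6-dimethoxyphenyl)propanal | O=CC[C@@H](c1c(OC)cc(O)c(OC)c1O)c1c(O)c(C(C)=O)c(O)cc1OC
F5 | step 7 | bis(trimethylsilyl) ether of 13 | O1c2c(OC)c(O[Si](C)(C)C)cc(OC)c2[C@@H]2C[C@H]1Oc1c2c(OC)cc(O[Si](C)(C)C)c1C(C)=O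
F6 | step 7 | 1-{3-[(4S)-2-bromo-5,8-dimethoxy-7-(trimethylsilyloxy)chroman-4-yl]-4-methoxy-2,6-bis(trimethylsilyloxy)phenyl}ethanone (both C2 epimers) | CC(=O)c1c(O[Si](C)(C)C)cc(OC)c([C@H]2CC(Br)Oc3c(OC)c(O[Si](C)(C)C)cc(OC)c32)c1O[Si](C)(C)C
F7 | step 7 | tris(trimethylsilyl) ether of F8 | CC(=O)c1c(O[Si](C)(C)C)cc(OC)c([C@H]2C[C@H](c3ccccc3)Oc3c(OC)c(O[Si](C)(C)C)cc(OC)c32)c1O[Si](C)(C)C
F8 | step 7 | 1-{2,6-dihydroxy-3-[(2R,4R)-7-hydroxy-5,8-dimethoxy-2-phenylchroman-4-yl]-4-methoxyphenyl}ethanone | CC(=O)c1c(O)cc(OC)c([C@H]2C[C@H](c3ccccc3)Oc3c(OC)c(O)cc(OC)c32)c1O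
F9 | step 6 | 2',6'-dihydroxy-4'-methoxychalcone | COc1cc(O)c(C(=O)/C=C/c2ccccc2)c(O)c1
F10 | step 6 | (E)-1-{(4R)-4-[3,6-dimethoxy-2,4-bis(methoxymethoxy)phenyl]-2,7-dihydroxy-5-methoxychroman-8-yl}-3-phenylprop-2-en-1-one (both C2 epimers) | OC1C[C@@H](c2c(OC)cc(OCOC)c(OC)c2OCOC)c2c(OC)cc(O)c(C(=O)/C=C/c3ccccc3)c2O1
F11 | step 4 | 3,6-dimethoxy-2,4-bis(methoxymethoxy)benzaldehyde | O=Cc1c(OC)cc(OCOC)c(OC)c1OCOC
A1 | alternative 1 | (2R)-7-hydroxy-5,8-dimethoxyflavanone | O=C1C[C@H](c2ccccc2)Oc2c(OC)c(O)cc(OC)c21
A2 | alternative 1 | (2R)-7-hydroxy-5,8-dimethoxyflavan-4-ol (either C4 epimer) | OC1C[C@H](c2ccccc2)Oc2c(OC)c(O)cc(OC)c21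
A3 | alternative 1 | 2',6'-dihydroxy-4'-methoxychalcone | COc1cc(O)c(C(=O)/C=C/c2ccccc2)c(O)c1
A4 | alternative 2 | 7-hydroxy-5,8-dimethoxyflavylium chloride | COc1cc(O)c(OC)c2[o+]c(-c3ccccc3)ccc12.[Cl-]
A5 | alternative 2 | 6-phenyl analogue of 13 (bridged ketal, flavan numbering 2R,4R) | O1c2c(OC)c(O)cc(OC)c2[C@@H]2C[C@@]1(c3ccccc3)Oc1c2c(OC)cc(O)c1C(C)=O
A6 | alternative 2 | 1-{2,6-dihydroxy-3-[(2S,4R)-7-hydroxy-5,8-dimethoxy-2-phenylchroman-4-yl]-4-methoxyphenyl}ethanone (2,4-cis) | CC(=O)c1c(O)cc(OC)c([C@H]2C[C@@H](c3ccccc3)Oc3c(OC)c(O)cc(OC)c32)c1O
A7 | alternative 3 | 1-{3-[(2,4-dihydroxy-3,6-dimethoxyphenyl)(hydroxy)methyl]-2,6-dihydroxy-4-methoxyphenyl}ethanone (racemic) | OC(c1c(OC)cc(O)c(OC)c1O)c1c(O)c(C(C)=O)c(O)cc1OC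
A8 | alternative 3 | ortho-quinone methide of ring A derived from A7 | O=C1C(OC)=C(O)C=C(OC)C1=Cc1c(O)c(C(C)=O)c(O)cc1OC
A9 | alternative 3 | styrene | C=Cc1ccccc1
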